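The synthesis cuts C10'–C11' and C11'–C12' in the acyclic side chain (C1' benzylic to C16'). The feature exploited is the C10'–C11'H(CH3)–C12'(=O)–C13'H2–C14'=C15' terminus: an epimerisable methine beside a β,γ-unsaturated ketone, remote from C5' and from the benzene ring. In one telescoped operation a primary C10' pinacol boronate takes up two sparteine-bound lithiated triisopropylbenzoates, ethyl then homoprenyl. Two stereospecific 1,2-migrations fix C11' as R under reagent control and deliver C12' as a C–B bond that masks the ketone, no ring being closed. The precursor is the bis-silylated aryl C1'–C10' dienyl boronate, built from 5-chloropent-1-yne without any protecting group at C10'.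

Key step: step 14

Remark on configuration: read from the SMILES, the target is 2'E, 5'R, 6'E, 11'R.
Remark on step 3: the Re-face preference of the (R)-configured phosphoric acid is assigned by analogy with aryl and alkenyl aldehydes; the antipodal acid is equally available should the sense be reversed.
Remark on design: C10' travels as a primary chloride that is inert until step 10. The phenol carries TIPS because it must outlast organolithiums, basic peroxide and the periodinane, which would oxidise a free 4-methoxyphenol. Both silyl groups leave together in the last step.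

Step 1
Reactants: 1 5-chloropent-1-yne
Product: 4 (E)-6-chloro-3-methylhex-2-en-1-ol, via alkenylalane 2 (not isolated), via lithium alanate 3 (not isolated)
Conditions: Me3Al (2 equiv), Cp2ZrCl2 (0.2 equiv), CH2Cl2, 0 °C to rt; volatiles removed; n-BuLi (1 equiv), hexane/THF, −30 to 0 °C; (CH2O)n, rt; aqueous work-up
Reagents that add atoms: trimethylaluminium C[Al](C)C; formaldehyde (as paraformaldehyde) C=O
Why: Zirconium-catalysed Negishi carboalumination adds methyl and aluminium syn across the terminal alkyne with aluminium at the terminus, which fixes the 6'E geometry, and the derived alanate is hydroxymethylated by formaldehyde with retention while the primary chloride stays inert.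

Step 2
Reactants: 4 (E)-6-chloro-3-methylhex-2-en-1-ol
Product: 5 (E)-6-chloro-3-methylhex-2-enal
Conditions: activated MnO2 (15 equiv), CH2Cl2, rt
Reagents that add atoms: none
Why: Allylic oxidation with MnO2 is neutral and selective for the allylic alcohol, so the E-enal should form without loss of geometry.

Step 3
Reactants: 5 (E)-6-chloro-3-methylhex-2-enal
Product: 6 (4R,5E)-9-chloro-6-methylnon-5-en-1-yn-4-ol
Conditions: allenylboronic acid pinacol ester (1.5 equiv), (R)-TRIP [(R)-3,3'-bis(2,4,6-triisopropylphenyl)-1,1'-binaphthyl-2,2'-diyl hydrogen phosphate, 10 mol %], 4 Å MS, toluene, −20 to 0 °C; aqueous work-up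
Reagents that add atoms: allenylboronic acid pinacol ester C=C=CB1OC(C)(C)C(C)(C)O1
Why: Chiral-phosphoric-acid-catalysed allenylboration (SE2' propargylation through a closed six-membered transition state in which the acid binds a boronate oxygen and the formyl hydrogen) should steer attack to the Re face of the enal and set C5' as R, the allenyl reagent giving only the homopropargylic regioisomer.

Step 4
Reactants: 6 (4R,5E)-9-chloro-6-methylnon-5-en-1-yn-4-ol
Product: 7 (4R,5E)-4-(tert-butyldimethylsilyloxy)-9-chloro-6-methylnon-5-en-1-yne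
Conditions: TBSCl, imidazole, DMF, rt
Reagents that add atoms: tert-butyldimethylsilyl chloride CC(C)(C)[Si](C)(C)Cl
Why: Imidazole-promoted O-silylation of a secondary alcohol leaves the C5' centre, the alkyne and the chloride untouched.

Step 5
Reactants: 8 4-methoxy-2-methylphenol
Product: 9 2-hydroxy-5-methoxy-3-methylbenzaldehyde
Conditions: MgCl2, Et3N, (CH2O)n, MeCN, reflux; dilute HCl work-up
Reagents that add atoms: formaldehyde (as paraformaldehyde) C=O
Why: The magnesium-mediated ortho-formylation (Casnati–Skattebøl reaction) delivers formaldehyde inside the magnesium phenoxide chelate to the only free ortho position, and a second formaldehyde accepts hydride to give the aldehyde.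

Step 6
Reactants: 9 2-hydroxy-5-methoxy-3-methylbenzaldehyde
Product: 10 5-methoxy-3-methyl-2-(triisopropylsilyloxy)benzaldehyde
Conditions: TIPSOTf, 2,6-lutidine, CH2Cl2, 0 °C to rt
Reagents that add atoms: triisopropylsilyl triflate CC(C)[Si](OS(=O)(=O)C(F)(F)F)(C(C)C)C(C)C
Why: Silylation with the silyl triflate overcomes the hindrance and the hydrogen bond of the 2,6-disubstituted phenol.

Step 7
Reactants: 10 5-methoxy-3-methyl-2-(triisopropylsilyloxy)benzaldehyde
Product: 11 [5-methoxy-3-methyl-2-(triisopropylsilyloxy)phenyl]methanol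
Conditions: NaBH4, EtOH/THF, 0 °C, short reaction time
Reagents that add atoms: none
Why: Borohydride reduction of the aldehyde is fast at 0 °C, and the bulk of TIPS together with the short contact time should suppress silyl migration to the new benzylic oxygen.

Step 8
Reactants: 11 [5-methoxy-3-methyl-2-(triisopropylsilyloxy)phenyl]methanol
Product: 12 1-(chloromethyl)-5-methoxy-3-methyl-2-(triisopropylsilyloxy)benzene
Conditions: PPh3, N-chlorosuccinimide, THF, 0 °C to rt
Reagents that add atoms: N-chlorosuccinimide O=C1CCC(=O)N1Cl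
Why: Appel-type chlorination through an alkoxyphosphonium salt converts the benzylic alcohol under neutral conditions that spare the aryl silyl ether.

Step 9
Reactants: 7 (4R,5E)-4-(tert-butyldimethylsilyloxy)-9-chloro-6-methylnon-5-en-1-yne; 12 1-(chloromethyl)-5-methoxy-3-methyl-2-(triisopropylsilyloxy)benzene
Product: 14 aryl C1'–C10' chloride (2'E,5'R,6'E; phenol as TIPS ether; C5'–OH as TBS ether), via dienylalane 13 (not isolated)
Conditions: 7, Me3Al (2.5 equiv), Cp2ZrCl2 (0.2 equiv), H2O (1 equiv), CH2Cl2, −30 to 0 °C; volatiles removed, THF; 12 (0.9 equiv), NiCl2(PPh3)2 (5 mol %) pre-reduced by n-BuLi (10 mol %) to zerovalent nickel, THF, 0 °C to rt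
Reagents that add atoms: trimethylaluminium C[Al](C)C
Why: Water-accelerated Negishi carboalumination (syn, aluminium terminal, hence 2'E) keeps the allylic silyl ether only briefly in contact with the Lewis acid, and the nickel-catalysed cross-coupling of alkenylalanes with benzylic chlorides proceeds with retention of alkene geometry, tolerates di-ortho-substituted benzylic chlorides and leaves the unactivated C10' chloride alone.

Step 10
Reactants: 14 aryl C1'–C10' chloride
Product: 15 aryl C1'–C10' iodide (2'E,5'R,6'E)
Conditions: NaI (5 equiv), acetone, reflux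
Reagents that add atoms: sodium iodide [Na+].[I-]
Why: The Finkelstein reaction exchanges the only SN2-active halide, driven by precipitation of NaCl, under neutral conditions harmless to both silyl ethers.

Step 11
Reactants: 15 aryl C1'–C10' iodide
Product: 17 aryl C1'–C10' pinacol boronate (2'E,5'R,6'E), via C10' alkyllithium 16 (not isolated)
Conditions: t-BuLi (2.1 equiv), Et2O/pentane, −78 °C; 2-isopropoxy-4,4,5,5-tetramethyl-1,3,2-dioxaborolane (1.5 equiv), −78 °C to rt; aqueous work-up
Reagents that add atoms: 2-isopropoxy-4,4,5,5-tetramethyl-1,3,2-dioxaborolane CC(C)OB1OC(C)(C)C(C)(C)O1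
Why: Iodine–lithium exchange outruns deprotonation at −78 °C, and the primary alkyllithium, a 4-pentenyl type with no favourable cyclisation onto C6'=C7', is trapped by electrophilic borylation.

Step 12
Reactants: 18 2,4,6-triisopropylbenzoic acid
Product: 19 ethyl 2,4,6-triisopropylbenzoate
Conditions: EtI, K2CO3, DMF, 40 °C
Reagents that add atoms: iodoethane CCI
Why: O-alkylation of the carboxylate (SN2 at iodoethane) avoids any attack at the shielded carbonyl carbon.

Step 13
Reactants: 18 2,4,6-triisopropylbenzoic acid; 20 4-methylpent-3-en-1-ol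
Product: 21 4-methylpent-3-enyl 2,4,6-triisopropylbenzoate
Conditions: PPh3, DIAD, THF, 0 °C to rt
Reagents that add atoms: none
Why: Mitsunobu esterification activates the primary alcohol instead of the hindered acid and does not touch the trisubstituted alkene.

Step 14
Reactants: 17 aryl C1'–C10' pinacol boronate; 19 ethyl 2,4,6-triisopropylbenzoate; 21 4-methylpent-3-enyl 2,4,6-triisopropylbenzoate
Product: 27 full-skeleton C12' pinacol boronate (2'E,5'R,6'E,11'R,12'R), via lithiated ethyl benzoate 22 (not isolated), via first boronate complex 23 (not isolated), via C11' secondary boronate 24 (not isolated), via lithiated homoprenyl benzoate 25 (not isolated), via second boronate complex 26 (not isolated)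
Conditions: first round: 19 (1.3 equiv), (−)-sparteine (1.3 equiv), s-BuLi (1.25 equiv), Et2O, −78 °C, 4 h; 17, −78 °C, then reflux; aq. NH4Cl wash, drying, no purification; second round: 21 (1.5 equiv), (−)-sparteine (1.5 equiv), s-BuLi (1.45 equiv), Et2O, −78 °C, 4 h; crude 24, −78 °C, then reflux
Reagents that add atoms: none
Why: The sparteine-bound base abstracts the pro-S proton beside each benzoate oxygen to give the configurationally stable (S)-α-oxyalkyllithiums 22 and 25, and each adds to the empty boron orbital with retention to form a tetracoordinate complex (23, then 26). On warming, the boron-bound carbon (C10', then C11') shifts antiperiplanar to the leaving triisopropylbenzoate, with inversion at the carbenoid carbon and retention in the migrating group, which forms C10'–C11' and then C11'–C12'. The closest known reaction type is iterative reagent-controlled lithiation–borylation of pinacol boronates (assembly-line homologation, a Matteson-type 1,2-metallate rearrangement), and both new bonds are acyclic, so no ring is closed. C11' becomes R and C12' becomes R solely through the (−)-sparteine used in each lithiation, independently of the distant C5' centre, and the C12' centre is deleted later by oxidation. The step needs chemoselectivity for boron over the two silyl ethers and the acidic C1'H2 group, which is secured because the Lewis-acidic boronate is the only fast electrophile at −78 °C and s-BuLi is kept below the amount of benzoate. It also needs a single insertion per round, which is secured because surplus carbenoid decomposes below the temperature at which the complexes rearrange, and the homoprenyl ester brings the C14'=C15' double bond in at its final position, so the α/γ regiochemistry problem of allylmetal additions never arises.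

Step 15
Reactants: 27 full-skeleton C12' pinacol boronate
Product: 28 C12' alcohol (2'E,5'R,6'E,11'R,12'R)
Conditions: 30 % aq. H2O2, 2 M NaOH, THF, 0 °C to rt
Reagents that add atoms: hydrogen peroxide OO
Why: Hydroperoxide adds to boron and the C12' carbon migrates from boron to oxygen with retention (boronate oxidation), conditions under which unactivated alkenes and the di-ortho-shielded aryl TIPS ether persist.

Step 16
Reactants: 28 C12' alcohol
Product: 29 bis-silylated C12' ketone (2'E,5'R,6'E,11'R)
Conditions: Dess–Martin periodinane (1.5 equiv), NaHCO3, CH2Cl2, 0 °C to rt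
Reagents that add atoms: none
Why: Buffered Dess–Martin oxidation is non-basic and nearly neutral, so neither epimerisation at C11' nor migration of the C14'=C15' bond into conjugation is expected, and the protected arene is not oxidised.

Step 17
Reactants: 29 bis-silylated C12' ketone
Product: 30 target 2-[(2E,5R,6E,11R)-5-hydroxy-3,7,11,15-tetramethyl-12-oxohexadeca-2,6,14-trienyl]-4-methoxy-6-methylphenol
Conditions: TBAF/AcOH (1:1, 6 equiv), THF, 0 °C to rt, under argon
Reagents that add atoms: none
Why: Fluoride-mediated desilylation buffered with acetic acid cleaves the aryl TIPS and the allylic TBS ether in one operation, and the medium stays too weakly basic to enolise the ketone and too weakly acidic to ionise the C5' allylic alcohol.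

Compound list
1 | 5-chloropent-1-yne | C#CCCCCl | starting material
2 | (E)-(5-chloro-2-methylpent-1-enyl)dimethylalane | C[Al](C)/C=C(\C)CCCCl | intermediate
3 | lithium butyl[(E)-5-chloro-2-methylpent-1-enyl]dimethylalanate | [Li+].CCCC[Al-](C)(C)/C=C(\C)CCCCl | intermediate
4 | (E)-6-chloro-3-methylhex-2-en-1-ol | OC/C=C(\C)CCCCl | intermediate
5 | (E)-6-chloro-3-methylhex-2-enal | O=C/C=C(\C)CCCCl | intermediate
6 | (4R,5E)-9-chloro-6-methylnon-5-en-1-yn-4-ol | C#CC[C@@H](O)/C=C(\C)CCCCl | intermediate
7 | (4R,5E)-4-(tert-butyldimethylsilyloxy)-9-chloro-6-methylnon-5-en-1-yne | C#CC[C@@H](O[Si](C)(C)C(C)(C)C)/C=C(\C)CCCCl | intermediate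
8 | 4-methoxy-2-methylphenol | COc1ccc(O)c(C)c1 | starting material
9 | 2-hydroxy-5-methoxy-3-methylbenzaldehyde | COc1cc(C)c(O)c(C=O)c1 | intermediate
10 | 5-methoxy-3-methyl-2-(triisopropylsilyloxy)benzaldehyde | COc1cc(C)c(O[Si](C(C)C)(C(C)C)C(C)C)c(C=O)c1 | intermediate
11 | [5-methoxy-3-methyl-2-(triisopropylsilyloxy)phenyl]methanol | COc1cc(C)c(O[Si](C(C)C)(C(C)C)C(C)C)c(CO)c1 | intermediate
12 | 1-(chloromethyl)-5-methoxy-3-methyl-2-(triisopropylsilyloxy)benzene | COc1cc(C)c(O[Si](C(C)C)(C(C)C)C(C)C)c(CCl)c1 | intermediate
13 | [(1E,4R,5E)-4-(tert-butyldimethylsilyloxy)-9-chloro-2,6-dimethylnona-1,5-dienyl]dimethylalane | C[Al](C)/C=C(\C)C[C@@H](O[Si](C)(C)C(C)(C)C)/C=C(\C)CCCCl | intermediate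
14 | 1-[(2E,5R,6E)-5-(tert-butyldimethylsilyloxy)-10-chloro-3,7-dimethyldeca-2,6-dienyl]-5-methoxy-3-methyl-2-(triisopropylsilyloxy)benzene | COc1cc(C)c(O[Si](C(C)C)(C(C)C)C(C)C)c(C/C=C(\C)C[C@@H](O[Si](C)(C)C(C)(C)C)/C=C(\C)CCCCl)c1 | intermediate
15 | 1-[(2E,5R,6E)-5-(tert-butyldimethylsilyloxy)-10-iodo-3,7-dimethyldeca-2,6-dienyl]-5-methoxy-3-methyl-2-(triisopropylsilyloxy)benzene | COc1cc(C)c(O[Si](C(C)C)(C(C)C)C(C)C)c(C/C=C(\C)C[C@@H](O[Si](C)(C)C(C)(C)C)/C=C(\C)CCCI)c1 | intermediate
16 | C10' lithio analogue of 15 (2'E,5'R,6'E) | COc1cc(C)c(O[Si](C(C)C)(C(C)C)C(C)C)c(C/C=C(\C)C[C@@H](O[Si](C)(C)C(C)(C)C)/C=C(\C)CCC[Li])c1 | intermediate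
17 | 1-[(2E,5R,6E)-5-(tert-butyldimethylsilyloxy)-3,7-dimethyl-10-(4,4,5,5-tetramethyl-1,3,2-dioxaborolan-2-yl)deca-2,6-dienyl]-5-methoxy-3-methyl-2-(triisopropylsilyloxy)benzene | COc1cc(C)c(O[Si](C(C)C)(C(C)C)C(C)C)c(C/C=C(\C)C[C@@H](O[Si](C)(C)C(C)(C)C)/C=C(\C)CCCB2OC(C)(C)C(C)(C)O2)c1 | intermediate
18 | 2,4,6-triisopropylbenzoic acid | CC(C)c1cc(C(C)C)c(C(=O)O)c(C(C)C)c1 | starting material
19 | ethyl 2,4,6-triisopropylbenzoate | CCOC(=O)c1c(C(C)C)cc(C(C)C)cc1C(C)C | intermediate
20 | 4-methylpent-3-en-1-ol | CC(C)=CCCO | starting material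
21 | 4-methylpent-3-enyl 2,4,6-triisopropylbenzoate | CC(C)=CCCOC(=O)c1c(C(C)C)cc(C(C)C)cc1C(C)C | intermediate
22 | (S)-1-lithioethyl 2,4,6-triisopropylbenzoate (sparteine complex, ligand not drawn) | C[C@H]([Li])OC(=O)c1c(C(C)C)cc(C(C)C)cc1C(C)C | intermediate
23 | lithium boronate complex of 17 with 22 (boron bears C10', pinacolate and the (S)-1-(aroyloxy)ethyl group) | [Li+].COc1cc(C)c(O[Si](C(C)C)(C(C)C)C(C)C)c(C/C=C(\C)C[C@@H](O[Si](C)(C)C(C)(C)C)/C=C(\C)CCC[B-]2(OC(C)(C)C(C)(C)O2)[C@@H](C)OC(=O)c3c(C(C)C)cc(C(C)C)cc3C(C)C)c1 | intermediate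
24 | 1-[(2E,5R,6E,11R)-5-(tert-butyldimethylsilyloxy)-3,7-dimethyl-11-(4,4,5,5-tetramethyl-1,3,2-dioxaborolan-2-yl)dodeca-2,6-dienyl]-5-methoxy-3-methyl-2-(triisopropylsilyloxy)benzene | COc1cc(C)c(O[Si](C(C)C)(C(C)C)C(C)C)c(C/C=C(\C)C[C@@H](O[Si](C)(C)C(C)(C)C)/C=C(\C)CCC[C@@H](C)B2OC(C)(C)C(C)(C)O2)c1 | intermediate
25 | (S)-1-lithio-4-methylpent-3-enyl 2,4,6-triisopropylbenzoate (sparteine complex, ligand not drawn) | CC(C)=CC[C@H]([Li])OC(=O)c1c(C(C)C)cc(C(C)C)cc1C(C)C | intermediate
26 | lithium boronate complex of 24 with 25 (boron bears C11', pinacolate and the (S)-1-(aroyloxy)-4-methylpent-3-enyl group) | [Li+].COc1cc(C)c(O[Si](C(C)C)(C(C)C)C(C)C)c(C/C=C(\C)C[C@@H](O[Si](C)(C)C(C)(C)C)/C=C(\C)CCC[C@@H](C)[B-]2(OC(C)(C)C(C)(C)O2)[C@@H](CC=C(C)C)OC(=O)c3c(C(C)C)cc(C(C)C)cc3C(C)C)c1 | intermediate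
27 | 1-[(2E,5R,6E,11R,12R)-5-(tert-butyldimethylsilyloxy)-3,7,11,15-tetramethyl-12-(4,4,5,5-tetramethyl-1,3,2-dioxaborolan-2-yl)hexadeca-2,6,14-trienyl]-5-methoxy-3-methyl-2-(triisopropylsilyloxy)benzene | COc1cc(C)c(O[Si](C(C)C)(C(C)C)C(C)C)c(C/C=C(\C)C[C@@H](O[Si](C)(C)C(C)(C)C)/C=C(\C)CCC[C@@H](C)[C@H](B2OC(C)(C)C(C)(C)O2)CC=C(C)C)c1 | intermediate
28 | 1-[(2E,5R,6E,11R,12R)-5-(tert-butyldimethylsilyloxy)-12-hydroxy-3,7,11,15-tetramethylhexadeca-2,6,14-trienyl]-5-methoxy-3-methyl-2-(triisopropylsilyloxy)benzene | COc1cc(C)c(O[Si](C(C)C)(C(C)C)C(C)C)c(C/C=C(\C)C[C@@H](O[Si](C)(C)C(C)(C)C)/C=C(\C)CCC[C@@H](C)[C@H](O)CC=C(C)C)c1 | intermediate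
29 | 1-[(2E,5R,6E,11R)-5-(tert-butyldimethylsilyloxy)-3,7,11,15-tetramethyl-12-oxohexadeca-2,6,14-trienyl]-5-methoxy-3-methyl-2-(triisopropylsilyloxy)benzene | COc1cc(C)c(O[Si](C(C)C)(C(C)C)C(C)C)c(C/C=C(\C)C[C@@H](O[Si](C)(C)C(C)(C)C)/C=C(\C)CCC[C@@H](C)C(=O)CC=C(C)C)c1 | intermediate
30 | 2-[(2E,5R,6E,11R)-5-hydroxy-3,7,11,15-tetramethyl-12-oxohexadeca-2,6,14-trienyl]-4-methoxy-6-methylphenol | COc1cc(C)c(O)c(C/C=C(\C)C[C@@H](O)/C=C(\C)CCC[C@@H](C)C(=O)CC=C(C)C)c1 | target

Total step count: 17. Longest linear sequence: 11 steps (1–4, 9–11, 14–17) from 5-chloropent-1-yne.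

Steps most likely to fail

Step 14.
- What may go wrong: deprotonation of the benzoates may be incomplete or unselective, in particular through competition from the allylic C–H bonds of 21. Unconsumed s-BuLi may capture the boronate. The bulky diamine-bound carbenoid may complex only slowly with the hindered secondary boronate. Imperfect enantioselection in the first lithiation would appear as a remote C11' epimer that is hard to separate.
- Fallback: it sets out from 19, 21 and 17 and returns at 27. The carbenoids are no longer made by deprotonation in front of the valuable boronate but are stored as α-stannyl benzoates. Compounds 19 and 21 are each lithiated (s-BuLi, (−)-sparteine, Et2O, −78 °C) and quenched with Me3SnCl. This gives (S)-1-(trimethylstannyl)ethyl 2,4,6-triisopropylbenzoate F1, which can be recrystallised to raise its enantiopurity, and (S)-4-methyl-1-(trimethylstannyl)pent-3-enyl 2,4,6-triisopropylbenzoate F2, which is freed of lithiation by-products by chromatography.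
- Tin–lithium exchange (n-BuLi, Et2O, −78 °C, retention) then regenerates 22 and 25 free of diamine, free of s-BuLi and in an exactly known amount. Compound 17 is homologated with the carbenoid from F1, 24 is now isolated and purified, and a second separate homologation with the carbenoid from F2 gives 27.

Step 9.
- What may go wrong: the Lewis acid may ionise the allylic silyl ether at C5' during carboalumination, residual Me3Al may transfer methyl to the benzylic chloride, or coupling may be sluggish next to the ortho TIPS ether.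
- Fallback: it sets out from 7 and 12 and returns at 14. The two events are separated and the polarity of the coupling is reversed. The alane 13 is quenched cold with I2 as soon as it has formed, giving (1E,4R,5E)-4-(tert-butyldimethylsilyloxy)-9-chloro-1-iodo-2,6-dimethylnona-1,5-diene F3, which is purified. Chloride 12 is converted by LiCl-assisted zinc insertion (Zn dust, LiCl, THF) into [5-methoxy-3-methyl-2-(triisopropylsilyloxy)benzyl]zinc chloride F4. Negishi coupling of F3 with F4 (Pd(PPh3)4, THF, rt) engages only the alkenyl iodide and gives 14 with retention of geometry.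

Step 3.
- What may go wrong: turnover may be slow and facial selectivity poor on a β,β-disubstituted enal, which is less electrophilic than the aldehydes for which the catalysis is established.
- Fallback: it sets out from 5 and returns at 6, replacing asymmetric induction by resolution. Barbier propargylation (Zn dust, propargyl bromide, THF/aq. NH4Cl, 0 °C) gives racemic (E)-9-chloro-6-methylnon-5-en-1-yn-4-ol F5. Sharpless kinetic resolution (Ti(OiPr)4, L-(+)-diisopropyl tartrate, t-BuOOH 0.6 equiv, 4 Å MS, CH2Cl2, −20 °C), run somewhat beyond half conversion, should epoxidise the S enantiomer faster. The product is (1S)-1-[(2R,3R)-3-(3-chloropropyl)-3-methyloxiran-2-yl]but-3-yn-1-ol F6, which is removed by chromatography and leaves 6.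

Further compounds
F1 | step 14 | (S)-1-(trimethylstannyl)ethyl 2,4,6-triisopropylbenzoate | C[C@H]([Sn](C)(C)C)OC(=O)c1c(C(C)C)cc(C(C)C)cc1C(C)C
F2 | step 14 | (S)-4-methyl-1-(trimethylstannyl)pent-3-enyl 2,4,6-triisopropylbenzoate | CC(C)=CC[C@H]([Sn](C)(C)C)OC(=O)c1c(C(C)C)cc(C(C)C)cc1C(C)C
F3 | step 9 | (1E,4R,5E)-4-(tert-butyldimethylsilyloxy)-9-chloro-1-iodo-2,6-dimethylnona-1,5-diene | I/C=C(\C)C[C@@H](O[Si](C)(C)C(C)(C)C)/C=C(\C)CCCCl
F4 | step 9 | [5-methoxy-3-methyl-2-(triisopropylsilyloxy)benzyl]zinc chloride | COc1cc(C)c(O[Si](C(C)C)(C(C)C)C(C)C)c(C[Zn]Cl)c1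
F5 | step 3 | racemic (E)-9-chloro-6-methylnon-5-en-1-yn-4-ol | C#CCC(O)/C=C(\C)CCCCl
F6 | step 3 | (1S)-1-[(2R,3R)-3-(3-chloropropyl)-3-methyloxiran-2-yl]but-3-yn-1-ol | C#CC[C@H](O)[C@H]1O[C@]1(C)CCCCl
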